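Readings and results come from a simulation for substances that don't exist, noise included.

I started from how slowly these flasks ran: after 4.00 min, Sunday's run had made product amounting to 13.1% of the substrate charged, so I wanted a rate for the catalyst itself.

| setting | Sunday's | Saturday's | Wednesday's | teal | grey |
|---|---|---|---|---|---|
| substrate | 0.46 M | 0.46 M | 1.3 M | 2.0 M | 0.46 M |
| reagent | 0.69 M | 0.69 M | 0.69 M | 0.690 M | 0.690 M |
| free catalyst | 23 mM (in portions, 4) | 23 mM (in portions, 4) | 23 mM (in portions, 4) | 23 mM | 23 mM (in portions, 4) |
| added ligand | 12 mM | 41 mM | 15 mM | 60 mM | 15 mM |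
| remark | run made earlier; portions every 100 s | run made earlier; portions every 100 s | run made earlier; portions every 100 s | everything together at the start | the portions of free catalyst follow each other after 100 s, the first at the start |
| time |  |  |  | 6.0 min | 6.0 min |

- Sunday's (time / min: product / %): 0.500: 1.0; 1.33: 3.9; 2.50: 5.8; 4.00: 13.1
- Saturday's (time / min: product / %): 1.00: 0.6; 2.00: 2.3; 3.00: 6.1; 4.00: 9.2
- Wednesday's (time / min: product / %): 0.500: 1.1; 1.33: 1.0; 2.50: 2.1; 4.00: 6.2

(standard deviation of a reading: 1 percentage point)

- the flask that ends with the higher amount of product, in percent of the substrate charged, or "neither" when 2 percentage points or less lies between them (teal / grey / neither)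
- final product, as a percentage of the substrate charged, in teal
- final product, as a percentage of the substrate charged, in grey



The first setting was portioning. By hand, a portion works only once it is in, so I counted the time the whole charge would have had to stand to give the same catalyst-time. At the last reading of each earlier run this was:

τ = 1.75 min

Grey reached 3.50 min and teal 6.0 min. I then defined T as molar product per catalyst charged per minute of τ, a turnover frequency.

The second setting was added ligand. By hand, it should divide T by (1 + [added ligand]/K). Sunday's run gave 1.50 min⁻¹ and Saturday's 1.05 min⁻¹, so I read K as 56.4 mM, a rough reading given the scatter. At grey's recipe, this gave T = 1.43 min⁻¹.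

The third setting was substrate. Wednesday's run, at grey's ligand level, gave 2.00 min⁻¹, so T rose with [substrate]. I fitted a flattening curve, T = Tmax[substrate]/([substrate] + Ks), with Ks = 0.360 M and Tmax = 2.56 min⁻¹.

For teal, with its ligand factor:

T = 1.33 min⁻¹, product = 9.17%

For grey, the first round gave:

product = 0.115 M, or 25.1%

I put that back in, which took the mean [substrate] to 0.402 M:

T = 1.35 min⁻¹, product = 23.6%

In teal, the mean [substrate] stayed at 1.91 M, so I kept the first answer. I expected grey to end higher.

The forecast said grey, with 7% for teal and 27% for grey, and it differed from my reckoning in calling the reaction “roughly zero order in substrate”.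

The flasks gave 10.7% in teal and 24.0% in grey.

    reagent + catalyst intermediate A ⇌ catalyst intermediate B (K = 1.80 L mol⁻¹, k = 0.210 L mol⁻¹ s⁻¹)
    catalyst intermediate B → catalyst intermediate C (k = 0.150 s⁻¹)
    free catalyst + added ligand ⇌ idle complex, settled at all times (K = 46.0 L mol⁻¹)
    catalyst intermediate D ⇌ free catalyst + product (K = 1.40 M, k = 0.180 s⁻¹)
    substrate + free catalyst → catalyst intermediate A (k = 0.460 L mol⁻¹ s⁻¹)
    catalyst intermediate C → by-product + catalyst intermediate D (k = 0.170 s⁻¹)

At 6.00 min, grey still held 72.2% of its substrate, and 33.7% of its catalyst stood as catalyst intermediate A. Grey's product over its catalyst-time is T = 1.37 min⁻¹. A neighbouring flask was grey with 0.0057 M of free catalyst. There, T = 1.43 min⁻¹ over the same τ gives 6.22%, and that neighbouring flask ended at 6.24%.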